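**Retrosynthetic overview**

1. Target ⇐ Shi epoxidation of the (E)-C9=C10 alkene, chelation-controlled reduction of a C5 ketone, O8 tigloylation, and palladium cyclocarbonylation of a C6-OH/C7-ethynyl pair to the α-methylene lactone.
2. Ten-membered carbocycle ⇐ Grob-type ring expansion (6 → 10) of a trans-decalin C5-alkoxide/C9-mesylate, formed in the same flask by SmI2 pinacol closure of ring B (C5–C6 bond).
3. Pinacol precursor ⇐ chelation-controlled Mukaiyama aldol (C9–C10 bond, quaternary C10) between the silyl enol ether of 2,6-dimethylcyclohexanone (ring A) and a C6–C9 aldehyde.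
4. C6–C9 aldehyde ⇐ organocatalytic Michael addition (C7–C8 bond, both stereocentres) of PMB-protected glycolaldehyde to a silylated nitroenyne made from silylpropynal and nitromethane.
5. Ring order: ring A (bought as 2-methylcyclohexanone) → ring B (pinacol) → ten-membered ring (fragmentation) → γ-lactone → epoxide.

Numbering used: germacrane numbering of the target. Ring C1–C10; C4 carries methyl C15, C5 the hydroxyl, C6 the lactone oxygen, C7 the acrylate carbon C11, C8 the tiglate, C9/C10 the epoxide, C10 methyl C14; C12 is the lactone carbonyl, C13 the exocyclic methylene.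

Assumption: 3-(trimethylsilyl)prop-2-ynal, nitromethane, 2-[(4-methoxybenzyl)oxy]acetaldehyde, 2-methylcyclohexanone and tigloyl chloride are bought; the trimethylsilyl and 4-methoxybenzyl (PMB) groups are protecting groups.

**Route**

Step 1
Reactants: 1 3-(trimethylsilyl)prop-2-ynal; 2 nitromethane
Product: 5 (E)-trimethyl(4-nitrobut-3-en-1-yn-1-yl)silane, via nitro alcohol 3 (not isolated), via mesylate 4 (not isolated)
Conditions: Et3N (10 mol %), MeNO2 (5 equiv), THF, 0 °C; then MsCl (1.1 equiv), Et3N (2.2 equiv), CH2Cl2, −20 °C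
Reagents that add atoms: none
Why: Henry (nitroaldol) addition, then sulfonylation and E1cB elimination, gives the conjugated nitroenyne as the thermodynamically favoured E isomer.

Step 2
Reactants: 5 (E)-trimethyl(4-nitrobut-3-en-1-yn-1-yl)silane; 6 2-[(4-methoxybenzyl)oxy]acetaldehyde
Product: 7 (2R,3S)-2-[(4-methoxybenzyl)oxy]-3-(nitromethyl)-5-(trimethylsilyl)pent-4-ynal
Conditions: (S)-2-[diphenyl(trimethylsilyloxy)methyl]pyrrolidine (10 mol %), 4-nitrophenol (10 mol %), toluene, 0 °C
Reagents that add atoms: none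
Why: Enamine-catalysed Michael addition (Hayashi–Jørgensen catalyst): the E-enamine of 6, shielded on one face by the diphenyl(silyloxy)methyl group, adds 1,4 to the nitroalkene through the acyclic synclinal transition state and sets C8 and C7 syn with catalyst-controlled absolute configuration.

Step 3
Reactants: 8 2-methylcyclohexan-1-one
Product: 10 [(2,6-dimethylcyclohex-1-en-1-yl)oxy]trimethylsilane, via 2,6-dimethylcyclohexanone 9 (not isolated)
Conditions: LiN(iPr)2, THF, −78 °C; MeI, −78 → 0 °C; then LiN(iPr)2, −78 °C; Me3SiCl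
Reagents that add atoms: iodomethane CI; chlorotrimethylsilane C[Si](C)(C)Cl
Why: Kinetic enolate methylation at the unsubstituted α-carbon, then enolisation of the 2,6-dimethyl ketone and O-silylation, give the only possible (tetrasubstituted) silyl enol ether; it is racemic and its methyl stereocentre (C4) is corrected in step 5.

Step 4
Reactants: 7 (2R,3S)-2-[(4-methoxybenzyl)oxy]-3-(nitromethyl)-5-(trimethylsilyl)pent-4-ynal; 10 [(2,6-dimethylcyclohex-1-en-1-yl)oxy]trimethylsilane (2 equiv)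
Product: 11 (2R)-2-[(1R,2R,3S)-1-hydroxy-2-[(4-methoxybenzyl)oxy]-3-(nitromethyl)-5-(trimethylsilyl)pent-4-yn-1-yl]-2,6-dimethylcyclohexan-1-one (both C6 epimers of the ring)
Conditions: MgBr2·OEt2 (3 equiv), CH2Cl2, −20 → 0 °C; aq. NH4Cl
Reagents that add atoms: none
Why: Chelation-controlled Mukaiyama aldol addition under neutral conditions (the acidic CH2NO2 group rules out basic enolates): MgBr2 bridges the aldehyde and PMB-ether oxygens so the enol silane attacks anti to C7 (8,9-syn), and the antiperiplanar open transition state keeps the larger ring CH2 out of the crowded slot between the metal-bound oxygen and C8, which sets quaternary C10 with O9 syn to C1 and anti to the C10 methyl, the pairing that later gives the E alkene.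

Step 5
Reactants: 11 (2R)-2-[(1R,2R,3S)-1-hydroxy-2-[(4-methoxybenzyl)oxy]-3-(nitromethyl)-5-(trimethylsilyl)pent-4-yn-1-yl]-2,6-dimethylcyclohexan-1-one
Product: 12 (1R,2R,3S)-1-[(1R,3R)-1,3-dimethyl-2-oxocyclohexyl]-2-[(4-methoxybenzyl)oxy]-3-(nitromethyl)-5-(trimethylsilyl)pent-4-yn-1-yl methanesulfonate
Conditions: MsCl, pyridine, 4-(dimethylamino)pyridine (cat.), 0 °C → rt; then TsOH·H2O (10 mol %), CHCl3, 40 °C
Reagents that add atoms: methanesulfonyl chloride CS(=O)(=O)Cl
Why: O-sulfonylation of the secondary alcohol, after which acid-catalysed enolisation at the only enolisable α-carbon (C4) equilibrates the ring methyl to the equatorial epimer, cis to the equatorial side chain.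

Step 6
Reactants: 12 (1R,2R,3S)-1-[(1R,3R)-1,3-dimethyl-2-oxocyclohexyl]-2-[(4-methoxybenzyl)oxy]-3-(nitromethyl)-5-(trimethylsilyl)pent-4-yn-1-yl methanesulfonate
Product: 14 (1R,2R,3R)-1-[(1R,3R)-1,3-dimethyl-2-oxocyclohexyl]-3-formyl-2-[(4-methoxybenzyl)oxy]-5-(trimethylsilyl)pent-4-yn-1-yl methanesulfonate, via silyl nitronate 13 (not isolated)
Conditions: Me3SiCl (1.5 equiv), DBU (1.2 equiv), CH2Cl2, 0 °C; then mCPBA (1.3 equiv), 0 °C
Reagents that add atoms: 3-chloroperoxybenzoic acid (mCPBA) OOC(=O)c1cccc(Cl)c1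
Why: Nef reaction through the silyl nitronate: peracid oxidation of the C=N bond of 13 releases the aldehyde when no base is left, so the propargylic C7 centre next to the new aldehyde is not epimerised.

Step 7
Reactants: 14 (1R,2R,3R)-1-[(1R,3R)-1,3-dimethyl-2-oxocyclohexyl]-3-formyl-2-[(4-methoxybenzyl)oxy]-5-(trimethylsilyl)pent-4-yn-1-yl methanesulfonate
Product: 16 (2S,3S,4S,5E,10R)-2-hydroxy-4-[(4-methoxybenzyl)oxy]-6,10-dimethyl-3-[(trimethylsilyl)ethynyl]cyclodec-5-en-1-one, via samarium diolate 15 (not isolated)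
Conditions: SmI2 (2.2 equiv), THF, −78 °C, then 0 °C; aq. NH4Cl
Reagents that add atoms: none
Why: Proposed new method: a SmI2 ketyl–carbonyl (pinacol) cyclisation is used to trigger a Grob fragmentation; the aldehyde ketyl adds to the ring A ketone through a chair in which C6–O, the C7 alkynyl group, C8–OPMB and C9–OMs are all equatorial, giving the trans-decalin cis-diolate 15 (this sets C6, with O6 trans to the C7 substituent), whose axial trivalent-samarium alkoxide on C5 is antiperiplanar across C5–C10 to the equatorial C9–OMs, so the C5–C10 bond breaks with loss of mesylate and delivers the ten-membered ring, the C5 ketone and the (E)-C9=C10 alkene stereospecifically; the closest known chemistry is the SmI2 Barbier cyclisation/Grob fragmentation sequence of iodoalkyl keto mesylates and the SmI2 intramolecular keto–aldehyde pinacol coupling.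

Step 8
Reactants: 16 (2S,3S,4S,5E,10R)-2-hydroxy-4-[(4-methoxybenzyl)oxy]-6,10-dimethyl-3-[(trimethylsilyl)ethynyl]cyclodec-5-en-1-one
Product: 17 (2S,3S,4S,5E,10R)-3-ethynyl-2-hydroxy-4-[(4-methoxybenzyl)oxy]-6,10-dimethylcyclodec-5-en-1-one
Conditions: Bu4NF, AcOH, THF, 0 °C
Reagents that add atoms: none
Why: Fluoride-mediated protodesilylation of the alkynylsilane, buffered with AcOH so that the α-hydroxy ketone (C4, C6) is not epimerised.

Step 9
Reactants: 17 (2S,3S,4S,5E,10R)-3-ethynyl-2-hydroxy-4-[(4-methoxybenzyl)oxy]-6,10-dimethylcyclodec-5-en-1-one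
Product: 18 (4R,6S,7R,8S,9E)-8-[(4-methoxybenzyl)oxy]-5-oxogermacra-9,11(13)-dien-12,6-olide
Conditions: PdCl2 (5 mol %), SnCl2 (5 mol %), PPh3 (10 mol %), CO (7 atm), MeCN, 75 °C
Reagents that add atoms: carbon monoxide [C-]#[O+]
Why: Norton cyclocarbonylation of a homopropargylic alcohol: an alkoxycarbonyl–palladium species formed from O6 and CO adds cis across the alkyne and protonolysis gives the α-methylene-γ-butyrolactone; C6 and C7 are untouched, so the trans ring fusion set in step 7 is carried over.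

Step 10
Reactants: 18 (4R,6S,7R,8S,9E)-8-[(4-methoxybenzyl)oxy]-5-oxogermacra-9,11(13)-dien-12,6-olide
Product: 19 (4R,6S,7R,8S,9E)-8-hydroxy-5-oxogermacra-9,11(13)-dien-12,6-olide
Conditions: DDQ (1.2 equiv), CH2Cl2/pH 7 buffer, 0 °C
Reagents that add atoms: none
Why: Oxidative PMB-ether cleavage (single-electron oxidation of the electron-rich arene, then hydrolysis of the oxocarbenium ion); the alkenes and the lactone are inert.

Step 11
Reactants: 19 (4R,6S,7R,8S,9E)-8-hydroxy-5-oxogermacra-9,11(13)-dien-12,6-olide; 20 (E)-2-methylbut-2-enoyl chloride (tigloyl chloride)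
Product: 21 (4R,6S,7R,8S,9E)-5-oxo-8-{[(E)-2-methylbut-2-enoyl]oxy}germacra-9,11(13)-dien-12,6-olide
Conditions: pyridine, 4-(dimethylamino)pyridine (cat.), CH2Cl2, 0 °C → rt
Reagents that add atoms: none
Why: Nucleophile-catalysed O-acylation of the only free hydroxyl (O5 is still masked as the ketone), with retention at C8 and of the E geometry of the tigloyl unit.

Step 12
Reactants: 21 (4R,6S,7R,8S,9E)-5-oxo-8-{[(E)-2-methylbut-2-enoyl]oxy}germacra-9,11(13)-dien-12,6-olide
Product: 22 (4R,5R,6S,7R,8S,9E)-5-hydroxy-8-{[(E)-2-methylbut-2-enoyl]oxy}germacra-9,11(13)-dien-12,6-olide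
Conditions: Zn(BH4)2, Et2O, −30 °C
Reagents that add atoms: none
Why: Chelation-controlled 1,2-reduction: Zn2+ bridges the C5 ketone and the C6 oxygen so hydride arrives anti to C7 (Cram-chelate model), the same face favoured by Felkin–Anh control from C4, giving the 5R alcohol; the neutral ethereal borohydride leaves the α-methylene lactone, the tiglate and the ring alkene alone.

Step 13
Reactants: 22 (4R,5R,6S,7R,8S,9E)-5-hydroxy-8-{[(E)-2-methylbut-2-enoyl]oxy}germacra-9,11(13)-dien-12,6-olide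
Product: 23 (4R,5R,6S,7S,8R,9R,10R)-9,10-epoxy-5-hydroxy-8-{[(E)-2-methylbut-2-enoyl]oxy}germacr-11(13)-en-12,6-olide
Conditions: 1,2:4,5-di-O-isopropylidene-β-D-erythro-2,3-hexodiulo-2,6-pyranose (30 mol %), KHSO5 (as 2KHSO5·KHSO4·K2SO4), K2CO3, Bu4NHSO4 (cat.), MeCN/CH2(OMe)2/aq. Na2B4O7, 0 °C
Reagents that add atoms: potassium peroxymonosulfate KHSO5 [K+].[O-]S(=O)(=O)OO
Why: Shi asymmetric epoxidation: the dioxirane of the D-fructose-derived ketone attacks the only electron-rich alkene through the spiro transition state that gives R,R epoxides from E-trisubstituted alkenes, setting C9 and C10 under reagent control, while the conjugated alkenes of the lactone and the tiglate do not react.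

**Compound list**

1 | 3-(trimethylsilyl)prop-2-ynal | C[Si](C)(C)C#CC=O | starting material
2 | nitromethane | C[N+](=O)[O-] | starting material
3 | 1-nitro-4-(trimethylsilyl)but-3-yn-2-ol (racemic) | C[Si](C)(C)C#CC(O)C[N+](=O)[O-] | intermediate
4 | 1-nitro-4-(trimethylsilyl)but-3-yn-2-yl methanesulfonate (racemic) | C[Si](C)(C)C#CC(OS(C)(=O)=O)C[N+](=O)[O-] | intermediate
5 | (E)-trimethyl(4-nitrobut-3-en-1-yn-1-yl)silane | C[Si](C)(C)C#C/C=C/[N+](=O)[O-] | intermediate
6 | 2-[(4-methoxybenzyl)oxy]acetaldehyde | O=CCOCc1ccc(OC)cc1 | starting material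
7 | (2R,3S)-2-[(4-methoxybenzyl)oxy]-3-(nitromethyl)-5-(trimethylsilyl)pent-4-ynal | O=C[C@H](OCc1ccc(OC)cc1)[C@@H](C#C[Si](C)(C)C)C[N+](=O)[O-] | intermediate
8 | 2-methylcyclohexan-1-one (racemic) | CC1CCCCC1=O | starting material
9 | 2,6-dimethylcyclohexan-1-one (cis/trans mixture) | CC1CCCC(C)C1=O | intermediate
10 | [(2,6-dimethylcyclohex-1-en-1-yl)oxy]trimethylsilane (racemic) | CC1CCCC(C)=C1O[Si](C)(C)C | intermediate
11 | (2R)-2-[(1R,2R,3S)-1-hydroxy-2-[(4-methoxybenzyl)oxy]-3-(nitromethyl)-5-(trimethylsilyl)pent-4-yn-1-yl]-2,6-dimethylcyclohexan-1-one (both C6 epimers of the ring) | CC1CCC[C@@](C)(C1=O)[C@@H](O)[C@H](OCc2ccc(OC)cc2)[C@@H](C#C[Si](C)(C)C)C[N+](=O)[O-] | intermediate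
12 | (1R,2R,3S)-1-[(1R,3R)-1,3-dimethyl-2-oxocyclohexyl]-2-[(4-methoxybenzyl)oxy]-3-(nitromethyl)-5-(trimethylsilyl)pent-4-yn-1-yl methanesulfonate | C[C@@H]1CCC[C@@](C)(C1=O)[C@@H](OS(C)(=O)=O)[C@H](OCc2ccc(OC)cc2)[C@@H](C#C[Si](C)(C)C)C[N+](=O)[O-] | intermediate
13 | O-trimethylsilyl nitronate of 12 (the CH2NO2 group of 12 becomes CH=N(O)OSiMe3; all stereocentres as in 12) | C[C@@H]1CCC[C@@](C)(C1=O)[C@@H](OS(C)(=O)=O)[C@H](OCc2ccc(OC)cc2)[C@@H](C#C[Si](C)(C)C)C=[N+]([O-])O[Si](C)(C)C | intermediate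
14 | (1R,2R,3R)-1-[(1R,3R)-1,3-dimethyl-2-oxocyclohexyl]-3-formyl-2-[(4-methoxybenzyl)oxy]-5-(trimethylsilyl)pent-4-yn-1-yl methanesulfonate | C[C@@H]1CCC[C@@](C)(C1=O)[C@@H](OS(C)(=O)=O)[C@H](OCc2ccc(OC)cc2)[C@@H](C#C[Si](C)(C)C)C=O | intermediate
15 | trans-decalin samarium diolate: 4,4a-bis[(diiodosamario)oxy]-2-[(4-methoxybenzyl)oxy]-5,8a-dimethyl-3-[(trimethylsilyl)ethynyl]decahydronaphthalen-1-yl methanesulfonate, configured as the free diol (1R,2R,3S,4S,4aR,5R,8aR) | C[C@@H]1CCC[C@]2(C)[C@@H](OS(C)(=O)=O)[C@H](OCc3ccc(OC)cc3)[C@@H](C#C[Si](C)(C)C)[C@H](O[Sm](I)I)[C@@]12O[Sm](I)I | intermediate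
16 | (2S,3S,4S,5E,10R)-2-hydroxy-4-[(4-methoxybenzyl)oxy]-6,10-dimethyl-3-[(trimethylsilyl)ethynyl]cyclodec-5-en-1-one | O=C1[C@H](C)CCC/C(C)=C/[C@H](OCc2ccc(OC)cc2)[C@@H](C#C[Si](C)(C)C)[C@@H]1O | intermediate
17 | (2S,3S,4S,5E,10R)-3-ethynyl-2-hydroxy-4-[(4-methoxybenzyl)oxy]-6,10-dimethylcyclodec-5-en-1-one | O=C1[C@H](C)CCC/C(C)=C/[C@H](OCc2ccc(OC)cc2)[C@@H](C#C)[C@@H]1O | intermediate
18 | (4R,6S,7R,8S,9E)-8-[(4-methoxybenzyl)oxy]-5-oxogermacra-9,11(13)-dien-12,6-olide | C=C1C(=O)O[C@@H]2C(=O)[C@H](C)CCC/C(C)=C/[C@H](OCc3ccc(OC)cc3)[C@@H]12 | intermediate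
19 | (4R,6S,7R,8S,9E)-8-hydroxy-5-oxogermacra-9,11(13)-dien-12,6-olide | C=C1C(=O)O[C@@H]2C(=O)[C@H](C)CCC/C(C)=C/[C@H](O)[C@@H]12 | intermediate
20 | (E)-2-methylbut-2-enoyl chloride (tigloyl chloride) | C/C=C(\C)C(Cl)=O | starting material
21 | (4R,6S,7R,8S,9E)-5-oxo-8-{[(E)-2-methylbut-2-enoyl]oxy}germacra-9,11(13)-dien-12,6-olide | C=C1C(=O)O[C@@H]2C(=O)[C@H](C)CCC/C(C)=C/[C@H](OC(=O)/C(C)=C/C)[C@@H]12 | intermediate
22 | (4R,5R,6S,7R,8S,9E)-5-hydroxy-8-{[(E)-2-methylbut-2-enoyl]oxy}germacra-9,11(13)-dien-12,6-olide | C=C1C(=O)O[C@@H]2[C@H](O)[C@H](C)CCC/C(C)=C/[C@H](OC(=O)/C(C)=C/C)[C@@H]12 | intermediate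
23 | (4R,5R,6S,7S,8R,9R,10R)-9,10-epoxy-5-hydroxy-8-{[(E)-2-methylbut-2-enoyl]oxy}germacr-11(13)-en-12,6-olide (CNP0165329.2) | C=C1C(=O)O[C@@H]2[C@H](O)[C@H](C)CCC[C@@]3(C)O[C@@H]3[C@H](OC(=O)/C(C)=C/C)[C@@H]12 | target

**Totals**

Total step count: 13. Longest linear sequence: 12 steps (steps 1, 2, 4–13); step 3 is a one-step side branch.

**Three steps most likely to fail**

Step 7 (the proposed new cascade). The ketyl may be reduced or couple intermolecularly before it reaches the hindered ketone, or the diolate may not fragment in the flask. The fallback separates the two events, each of which is known chemistry, and sets out from 14. SmI2 (2.2 equiv) with t-BuOH (2 equiv) in THF at −78 °C and a cold proton quench gives the isolable pinacol product (1R,2R,3S,4S,4aR,5R,8aR)-4,4a-dihydroxy-2-[(4-methoxybenzyl)oxy]-5,8a-dimethyl-3-[(trimethylsilyl)ethynyl]decahydronaphthalen-1-yl methanesulfonate F3. KH in THF at 0 °C then brings about the classical Wharton–Grob fragmentation of this 1,3-diol monomesylate, and the route is rejoined at 16.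

Step 4 (Mukaiyama aldol). The tetrasubstituted enol silane may be too unreactive towards the MgBr2 chelate, or the C9/C10 pairing may be poorly controlled; only the isomer drawn can give the E alkene. The fallback changes the nucleophile from an enol silane reacting through an open transition state to a pre-formed, non-basic metal enolate reacting through a closed one. It sets out from 10: TiCl4 (1.0 equiv, CH2Cl2, 20 °C) converts it into trichloro[(2,6-dimethylcyclohex-1-en-1-yl)oxy]titanium F1. F1 adds to 7 at −78 °C with titanium bound to the enolate oxygen, the aldehyde oxygen and the PMB ether, a mode that is syn-selective whatever the enolate geometry. Aqueous work-up rejoins the route at 11.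

Step 6 (Nef reaction). The primary nitro group sits next to an epimerisable propargylic centre, and a free nitronate could add to the ring ketone. The fallback is a reductive rather than oxidative unmasking and sets out from 12. SnCl2·2H2O, PhSH and Et3N (MeCN, 20 °C) reduce the nitro group to the aldoxime (1R,2R,3S)-1-[(1R,3R)-1,3-dimethyl-2-oxocyclohexyl]-3-[(hydroxyimino)methyl]-2-[(4-methoxybenzyl)oxy]-5-(trimethylsilyl)pent-4-yn-1-yl methanesulfonate F2. Transoximation with aqueous glyoxylic acid (THF, 20 °C) then releases the aldehyde, and the route is rejoined at 14.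

Further compounds
F1 | step 4 | trichloro[(2,6-dimethylcyclohex-1-en-1-yl)oxy]titanium | CC1CCCC(C)=C1O[Ti](Cl)(Cl)Cl
F2 | step 6 | (1R,2R,3S)-1-[(1R,3R)-1,3-dimethyl-2-oxocyclohexyl]-3-[(hydroxyimino)methyl]-2-[(4-methoxybenzyl)oxy]-5-(trimethylsilyl)pent-4-yn-1-yl methanesulfonate | C[C@@H]1CCC[C@@](C)(C1=O)[C@@H](OS(C)(=O)=O)[C@H](OCc2ccc(OC)cc2)[C@@H](C#C[Si](C)(C)C)C=NO
F3 | step 7 | (1R,2R,3S,4S,4aR,5R,8aR)-4,4a-dihydroxy-2-[(4-methoxybenzyl)oxy]-5,8a-dimethyl-3-[(trimethylsilyl)ethynyl]decahydronaphthalen-1-yl methanesulfonate | C[C@@H]1CCC[C@]2(C)[C@@H](OS(C)(=O)=O)[C@H](OCc3ccc(OC)cc3)[C@@H](C#C[Si](C)(C)C)[C@H](O)[C@@]12O
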